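1. From 8.00 min on, Sunday's flask, the one asked about, barely moves, so a first estimate for 1.5 h is the mean of its triple product readings from then on, 17.2%.

| flask | substrate | partner | remark | time |
|---|---|---|---|---|
| Sunday's | 0.10 M | 2 equiv | the very flask that is asked about, followed so far |  |
| Wednesday's | 0.20 M | 2 equiv | run made earlier |  |
| flask | 0.10 M | 2.00 equiv |  | 1.5 h |

| run | time / min | triple product / % | first product / % |
|---|---|---|---|
| Sunday's | 4.00 | 13.7 | 14.7 |
| Sunday's | 8.00 | 17.4 | 14.1 |
| Sunday's | 10.0 | 15.9 | 11.6 |
| Sunday's | 15.0 | 17.0 | 11.4 |
| Sunday's | 20.0 | 18.3 | 11.8 |
| Wednesday's | 8.00 | 20.9 | 11.9 |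
| Wednesday's | 15.0 | 21.7 | 9.9 |
| Wednesday's | 20.0 | 21.4 | 8.2 |
| Wednesday's | 30.0 | 21.7 | 9.9 |
| Wednesday's | 40.0 | 23.1 | 12.1 |

(readings scatter by 1 percentage point)

* equivalents of partner to substrate, everything else as given, that leave most triple product at 1.5 h
* the amount of triple product then, in percent of the substrate charged
* the amount of triple product with the amounts as given

2. The objection is that a stall needs a cause, so the partner is counted, taking each step to add one partner. At 20.0 min, triple and first product carry 0.667 additions per substrate, while 69.9% of the substrate is unseen. If no partner remains, those unseen molecules carry on average 1.91 additions, which looks like a double product, with partner as the limiting reagent.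

3. An equilibrium could stall Sunday's flask too, so Wednesday's flask is looked at: at twice the concentration and the same equivalents, it reads 21.4% at 20.0 min, which is 3.1 percentage points above Sunday's reading at that time. A pure count predicts no change, so this gap, against a scatter of 1 point, suggests that some partner is lost without adding to substrate.

4. The quantity to carry is therefore the addition shortfall: 3 additions per substrate, less the equivalents of partner that actually add, which here is at least 1.00. Closing it takes more than 3 equiv, by an unknown loss, and once it is closed this reckoning expects the substrate to end as triple product, which is more than the 28% of the forecast.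

5. The forecast gave 20% as the flask stands and 28% at 4 equiv, adding “The optimum is therefore a guess”.

6. The flask gives 19.2%, with partner at 0%, and the best charge is 5.10 equiv, giving 95.3%.

    partner + double product → triple product + released group (k = 0.0769 M⁻¹ s⁻¹)
    substrate + partner → first product + released group (k = 0.228 M⁻¹ s⁻¹)
    partner + first product → double product + released group (k = 0.477 M⁻¹ s⁻¹)
    partner → decomposed reagent (k = 0.00278 s⁻¹)
    partner + triple product ⇌ tetra adduct + released group (K = 14.0, k = 0.181 M⁻¹ s⁻¹)
    partner → decomposition product (k = 1.65 × 10⁻⁵ s⁻¹)

Decomposed reagent took 0.230 equivalents in the flask, so its shortfall is 1.23 additions per substrate, not the bare 1.00. The neighbouring flask, charged with 3.40 equiv of partner, lost 0.677 equivalents to decomposed reagent, so its shortfall is 0.277 additions per substrate. That neighbouring flask ends with 72.5% triple product and 26.5% double product.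

(The readings come from a simulation for an exercise, and the scatter is random.)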